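**Retrosynthetic overview**
1. The target is 2,4-dimethoxyphenol carrying an n-C23 chain at its only free ortho carbon; the arene is bought, so no ring is formed.
2. Side chain: cut the C1'–C2' bond, giving a benzylic carbinol from a salicylaldehyde and a C22 Grignard reagent; the carbinol OH is then removed by ionic hydrogenation.
3. Aldehyde: from 2,4-dimethoxyphenol by Mg-mediated, ortho-specific formylation.

Assumption: the target has no stereocentre and no stereogenic double bond, so "single enantiomer" imposes no requirement; the carbinol 6 is used as the racemate and its centre is erased in step 3. 2,4-Dimethoxyphenol and 1-bromodocosane are taken as purchasable.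

**Step 1**
Reactants: 1 2,4-dimethoxyphenol
Product: 3 2-hydroxy-3,5-dimethoxybenzaldehyde, via 2-(hydroxymethyl)-4,6-dimethoxyphenol 2 (not isolated)
Conditions: MgCl2 (1.5 equiv), Et3N (3.75 equiv), (CH2O)n (7 equiv), MeCN, reflux; then 1 M HCl
Reagents that add atoms: paraformaldehyde (formaldehyde source), C=O
Why: Casnati–Skattebøl ortho-formylation, in which the magnesium phenoxide delivers formaldehyde through a chelate only to the ortho carbon (C6 is the single free one) and the resulting salicyl alcohol 2 is oxidised in the flask by a second formaldehyde through Oppenauer-type hydride transfer.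

**Step 2**
Reactants: 3 2-hydroxy-3,5-dimethoxybenzaldehyde; 4 1-bromodocosane
Product: 6 2-(1-hydroxytricosyl)-4,6-dimethoxyphenol (racemic), via docosylmagnesium bromide 5 (not isolated)
Conditions: 4 (2.5 equiv), Mg (3 equiv), cat. I2, THF, 55 °C; then 3, THF, 0 °C to rt; 1 M HCl, 0 °C
Reagents that add atoms: magnesium, [Mg] (its atom is kept only in intermediate 5, not in 6)
Why: Grignard addition to a non-enolisable aromatic aldehyde, where the first equivalent deprotonates the phenol and the second adds to C=O to give the secondary benzylic alcohol as a racemate (no stereocontrol is needed because this centre is removed in step 3).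

**Step 3**
Reactants: 6 2-(1-hydroxytricosyl)-4,6-dimethoxyphenol (racemic)
Product: 7 2,4-dimethoxy-6-tricosylphenol (target)
Conditions: Et3SiH (4 equiv), TFA (10 equiv), CH2Cl2 (dilute), 0 °C to rt
Reagents that add atoms: none
Why: Ionic hydrogenation (Kursanov–Parnes type), in which TFA activates the benzylic C–O bond made labile by the ortho hydroxyl and Et3SiH delivers hydride to that carbon, giving the CH2 group while aryl methyl ethers and the phenol are inert to these conditions.

**Compound list**
1 | 2,4-dimethoxyphenol | COc1ccc(O)c(OC)c1 | starting material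
2 | 2-(hydroxymethyl)-4,6-dimethoxyphenol (present as its magnesium salt, drawn neutral) | OCc1cc(OC)cc(OC)c1O | intermediate
3 | 2-hydroxy-3,5-dimethoxybenzaldehyde | O=Cc1cc(OC)cc(OC)c1O | intermediate
4 | 1-bromodocosane | CCCCCCCCCCCCCCCCCCCCCCBr | starting material
5 | docosylmagnesium bromide | CCCCCCCCCCCCCCCCCCCCCC[Mg]Br | intermediate
6 | 2-(1-hydroxytricosyl)-4,6-dimethoxyphenol (racemic) | CCCCCCCCCCCCCCCCCCCCCCC(O)c1cc(OC)cc(OC)c1O | intermediate
7 | 2,4-dimethoxy-6-tricosylphenol (achiral) | CCCCCCCCCCCCCCCCCCCCCCCc1cc(OC)cc(OC)c1O | target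

**Totals**
Total step count: 3. Longest linear sequence: 3 (1 → 3 → 6 → 7).

**Steps most likely to fail, with fallbacks**

Step 1 (ortho-formylation). A guaiacol-type phenol can chelate magnesium through its ortho methoxy group and stall, or give diarylmethane by-products. The fallback sets out from 1 and comes back to the route at 7. O-Allylation of 1 (allyl bromide, K2CO3, acetone, reflux) gives 1-(allyloxy)-2,4-dimethoxybenzene F1. Aromatic Claisen rearrangement (N,N-diethylaniline, 200 °C) can go only to the one free ortho carbon and gives 2-allyl-4,6-dimethoxyphenol F2. Cross-metathesis with commercial 1-docosene (3 equiv, Grubbs II, CH2Cl2, 40 °C) gives 2,4-dimethoxy-6-(tricos-2-en-1-yl)phenol F3, mainly E, and the geometry is irrelevant. Hydrogenation (H2, Pd/C, EtOAc) saturates it to 7.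

Step 2 (Grignard addition). The waxy C22 bromide may form the Grignard reagent sluggishly, with Wurtz coupling, and the reagent may add poorly to the magnesium phenoxide of 3. The fallback sets out from 3, with 4 as chain source, and comes back at 7. Heating 4 with PPh3 (toluene/MeCN, reflux) gives docosyltriphenylphosphonium bromide F4. KHMDS (THF, 0 °C) turns it into docosylidenetriphenylphosphorane F5, used at 2.2 equiv because the first equivalent is consumed by the phenol. Wittig olefination of 3 gives 2,4-dimethoxy-6-(tricos-1-en-1-yl)phenol F6, mainly Z. Hydrogenation (H2, Pd/C, EtOAc) gives 7.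

Step 3 (ionic deoxygenation). The benzylic electrophile may attack the electron-rich ring of another molecule (Friedel–Crafts self-alkylation) instead of being reduced. The fallback sets out from 6 and comes back at 7, with the phenol masked and the C–O bond cleaved by catalytic hydrogenolysis instead of hydride transfer. Ac2O, pyridine and cat. DMAP give the diacetate 1-(2-acetoxy-3,5-dimethoxyphenyl)tricosyl acetate F7. Hydrogenolysis of the benzylic acetate (H2, Pd/C, EtOAc–AcOH) gives 2,4-dimethoxy-6-tricosylphenyl acetate F8. K2CO3 in MeOH–THF removes the aryl acetate to give 7.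

**Further compounds**
F1 | step 1 | 1-(allyloxy)-2,4-dimethoxybenzene | C=CCOc1ccc(OC)cc1OC
F2 | step 1 | 2-allyl-4,6-dimethoxyphenol | C=CCc1cc(OC)cc(OC)c1O
F3 | step 1 | (E)-2,4-dimethoxy-6-(tricos-2-en-1-yl)phenol | CCCCCCCCCCCCCCCCCCCC/C=C/Cc1cc(OC)cc(OC)c1O
F4 | step 2 | docosyltriphenylphosphonium bromide | CCCCCCCCCCCCCCCCCCCCCC[P+](c1ccccc1)(c1ccccc1)c1ccccc1.[Br-]
F5 | step 2 | docosylidenetriphenylphosphorane | CCCCCCCCCCCCCCCCCCCCCC=P(c1ccccc1)(c1ccccc1)c1ccccc1
F6 | step 2 | (Z)-2,4-dimethoxy-6-(tricos-1-en-1-yl)phenol | CCCCCCCCCCCCCCCCCCCCC/C=C\c1cc(OC)cc(OC)c1O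
F7 | step 3 | 1-(2-acetoxy-3,5-dimethoxyphenyl)tricosyl acetate (racemic) | CCCCCCCCCCCCCCCCCCCCCCC(OC(C)=O)c1cc(OC)cc(OC)c1OC(C)=O
F8 | step 3 | 2,4-dimethoxy-6-tricosylphenyl acetate | CCCCCCCCCCCCCCCCCCCCCCCc1cc(OC)cc(OC)c1OC(C)=O
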